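**Retrosynthetic overview**

1. The 14-membered carbocycle is closed last by an intramolecular Nozaki–Hiyama–Kishi addition of the C12 alkenyl iodide to the C13 aldehyde.
2. The seco chain comes from a boron aldol that joins C5–C6, followed by an Evans–Tishchenko reduction (C7–OH, C5–OAc, 1,3-anti). The partners are fragment A (aldehyde, C1–C5 and C13–C18, ten carbons) and fragment B (methyl ketone, C6–C12 with C19 and C20, nine carbons).
3. Fragment A: the ε-lactone is made by Baeyer–Villiger ring expansion of a 2,2,5-trisubstituted cyclohexanone (C1 by rhodium-catalysed vinyl 1,4-addition, C4 by formylation then methylation); the α-methylene group follows by a Mannich/elimination sequence.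
4. Fragment B: Z-selective Wittig reaction of silylated acetoin with the ylide derived from pent-3-yn-1-ol (hydrozirconation–iodination gives the E alkenyl iodide).
5. Ring order: six-membered carbocycle (bought) → seven-membered lactone (step 7) → 14-membered carbocycle (step 21).

Locants are cembrane numbers: C1 is the ring CH carrying C15(=C17H2)–C16(=O)–O–C4; C4 is quaternary (C18 methyl); C5 OAc; C7 OH; C8(C19)=C9; C11=C12(C20); C13 OH. The target is 1S,4S,5R,7R,13R,8Z,11E.

Assumption: the (S)-configured sulfonamide ligand in step 21 is taken to favour the 13R carbinol; its enantiomer is used if the first run shows the opposite sense.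

**Fragment A**

Step 1
Reactants: 1 cyclohex-2-en-1-one; 2 potassium vinyltrifluoroborate
Product: 3 (3R)-3-ethenylcyclohexan-1-one
Conditions: [Rh(cod)2]BF4 (3 mol %, cod = cycloocta-1,5-diene), (R)-2,2'-bis(diphenylphosphanyl)-1,1'-binaphthyl (3.3 mol %), toluene/H2O 4:1, 100 °C
Reagents that add atoms: none
Why: Hayashi–Miyaura rhodium-catalysed asymmetric 1,4-addition, in which the (R)-BINAP catalyst transfers the vinyl group to one face of the enone and sets the future C1 (R here, 1S in the target) in high ee.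

Step 2
Reactants: 3 (3R)-3-ethenylcyclohexan-1-one; 4 ethyl formate
Product: 5 (2Z,5R)-5-ethenyl-2-(hydroxymethylidene)cyclohexan-1-one
Conditions: NaH (1.1 equiv), EtOH (cat.), Et2O, 0 °C → rt; aq. HCl work-up
Reagents that add atoms: none
Why: Crossed Claisen condensation (formylation) under equilibrating conditions puts C5 on the less hindered α-carbon, remote from the vinyl-bearing centre, as the chelated Z enol; no new stereocentre.

Step 3
Reactants: 5 (2Z,5R)-5-ethenyl-2-(hydroxymethylidene)cyclohexan-1-one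
Product: 6 (1S,4R)-4-ethenyl-1-methyl-2-oxocyclohexane-1-carbaldehyde
Conditions: MeI (3 equiv), K2CO3, acetone, reflux
Reagents that add atoms: iodomethane, CI
Why: C-alkylation of the β-keto aldehyde enolate, in which MeI attacks axially on the half-chair that keeps vinyl equatorial, so methyl enters cis to vinyl and the quaternary C4 forms with the formyl group trans to the C14 arm (about 4:1 expected, minor isomer removed by chromatography at 7).

Step 4
Reactants: 6 (1S,4R)-4-ethenyl-1-methyl-2-oxocyclohexane-1-carbaldehyde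
Product: 7 (2S,5R)-2-(dimethoxymethyl)-5-ethenyl-2-methylcyclohexan-1-one
Conditions: HC(OMe)3, MeOH, p-toluenesulfonic acid monohydrate (2 mol %), 0 °C → rt; Et3N quench
Reagents that add atoms: trimethyl orthoformate, COC(OC)OC
Why: Chemoselective acetalisation, since the aldehyde is far more reactive than the hindered α-quaternary ketone; the acetal masks C5 through the peracid and enolate steps.

Step 5
Reactants: 7 (2S,5R)-2-(dimethoxymethyl)-5-ethenyl-2-methylcyclohexan-1-one
Product: 9 (2S,5S)-2-(dimethoxymethyl)-5-(2-hydroxyethyl)-2-methylcyclohexan-1-one, via alkyl-9-BBN adduct 8 (not isolated)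
Conditions: 9-BBN (1.3 equiv), THF, 0 °C → rt; then 3 M NaOH, 30% H2O2, 0 °C
Reagents that add atoms: hydrogen peroxide, OO
Why: Hydroboration–oxidation, in which 9-BBN adds anti-Markovnikov to the monosubstituted alkene faster than it reduces the hindered 2,2-disubstituted ketone, giving the C13 primary alcohol.

Step 6
Reactants: 9 (2S,5S)-2-(dimethoxymethyl)-5-(2-hydroxyethyl)-2-methylcyclohexan-1-one
Product: 10 (2S,5S)-5-{2-[tert-butyl(diphenyl)silyl]oxyethyl}-2-(dimethoxymethyl)-2-methylcyclohexan-1-one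
Conditions: TBDPSCl, imidazole, CH2Cl2, rt
Reagents that add atoms: tert-butyl(chloro)diphenylsilane, CC(C)(C)[Si](Cl)(c1ccccc1)c1ccccc1
Why: Standard silylation of the primary alcohol; the TBDPS ether survives peracid, LiN(iPr)2 and aqueous acid.

Step 7
Reactants: 10 (2S,5S)-5-{2-[tert-butyl(diphenyl)silyl]oxyethyl}-2-(dimethoxymethyl)-2-methylcyclohexan-1-one
Product: 11 (4S,7S)-4-{2-[tert-butyl(diphenyl)silyl]oxyethyl}-7-(dimethoxymethyl)-7-methyloxepan-2-one
Conditions: mCPBA (dried, 2 equiv), CH2Cl2, 0 °C → rt, 24–48 h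
Reagents that add atoms: 3-chloroperoxybenzoic acid, OOC(=O)c1cccc(Cl)c1
Why: Baeyer–Villiger oxidation, in which the fully substituted α-carbon migrates with retention, so the lactone oxygen is delivered to C4 with its configuration intact.

Step 8
Reactants: 11 (4S,7S)-4-{2-[tert-butyl(diphenyl)silyl]oxyethyl}-7-(dimethoxymethyl)-7-methyloxepan-2-one
Product: 15 (4S,7S)-4-{2-[tert-butyl(diphenyl)silyl]oxyethyl}-7-(dimethoxymethyl)-7-methyl-3-methylideneoxepan-2-one, via lithium enolate 12 (not isolated), via Mannich base 13 (not isolated), via trimethylammonium iodide 14 (not isolated)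
Conditions: LiN(iPr)2, THF, −78 °C; CH2=NMe2+ I−, −78 °C → rt; MeI, MeOH, rt; aq. NaHCO3, EtOAc, rt
Reagents that add atoms: N,N-dimethylmethyleneiminium iodide (Eschenmoser's salt), C=[N+](C)C.[I-]
Why: Mannich reaction of the only possible lactone enolate (C15), N-methylation and Hofmann-type elimination give the exocyclic methylene; no stereocentre is touched.

Step 9
Reactants: 15 (4S,7S)-4-{2-[tert-butyl(diphenyl)silyl]oxyethyl}-7-(dimethoxymethyl)-7-methyl-3-methylideneoxepan-2-one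
Product: 16 (2S,5S)-5-{2-[tert-butyl(diphenyl)silyl]oxyethyl}-2-methyl-6-methylidene-7-oxooxepane-2-carbaldehyde
Conditions: CF3CO2H/H2O 9:1, CHCl3, 0 °C → rt
Reagents that add atoms: water, O
Why: Acid hydrolysis of the dimethyl acetal; the tertiary C4–O bond does not ionise next to the electron-poor formyl carbon, and the aldehyde has no α-hydrogen to epimerise.

**Fragment B**

Step 10
Reactants: 17 pent-3-yn-1-ol
Product: 19 (3E)-4-iodopent-3-en-1-ol, via alkenylzirconocene 18 (not isolated)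
Conditions: Cp2Zr(H)Cl (2.5 equiv), THF, rt; then I2, 0 °C
Reagents that add atoms: iodine, II
Why: Hydrozirconation–iodination, in which syn addition of Zr–H, equilibration of zirconium to the methyl-bearing carbon and iodinolysis with retention give the E alkenyl iodide.

Step 11
Reactants: 19 (3E)-4-iodopent-3-en-1-ol
Product: 20 (2E)-2,5-diiodopent-2-ene
Conditions: I2, PPh3, imidazole, CH2Cl2, 0 °C → rt
Reagents that add atoms: iodine, II
Why: Appel-type iodination of the primary alcohol by SN2 displacement of the oxyphosphonium group; the alkene geometry is untouched.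

Step 12
Reactants: 20 (2E)-2,5-diiodopent-2-ene
Product: 21 [(3E)-4-iodopent-3-en-1-yl](triphenyl)phosphonium iodide
Conditions: PPh3, MeCN, 80 °C
Reagents that add atoms: triphenylphosphine, c1ccc(cc1)P(c1ccccc1)c1ccccc1
Why: SN2 quaternisation of PPh3 by the primary iodide; the alkenyl iodide is inert.

Step 13
Reactants: 22 3-hydroxybutan-2-one
Product: 23 3-[tert-butyl(dimethyl)silyl]oxybutan-2-one
Conditions: TBSCl, imidazole, CH2Cl2, rt
Reagents that add atoms: tert-butyl(chloro)dimethylsilane, CC(C)(C)[Si](C)(C)Cl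
Why: Silylation of the α-hydroxy ketone (racemic; this centre is later oxidised) provides the α-oxygen substituent that steers the Wittig reaction to the Z alkene.

Step 14
Reactants: 21 [(3E)-4-iodopent-3-en-1-yl](triphenyl)phosphonium iodide; 23 3-[tert-butyl(dimethyl)silyl]oxybutan-2-one
Product: 25 tert-butyl{[(3Z,6E)-7-iodo-3-methylocta-3,6-dien-2-yl]oxy}dimethylsilane, via phosphorus ylide 24 (not isolated)
Conditions: 21, NaN(SiMe3)2, THF, −78 °C → 0 °C; then 23, −78 °C → rt
Reagents that add atoms: none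
Why: Wittig olefination of an α-alkoxy ketone with a non-stabilised ylide (Still's Z-selective variant) places the oxygenated carbon C7 cis to C10 and so sets the 8Z trisubstituted alkene.

Step 15
Reactants: 25 tert-butyl{[(3Z,6E)-7-iodo-3-methylocta-3,6-dien-2-yl]oxy}dimethylsilane
Product: 26 (3Z,6E)-7-iodo-3-methylocta-3,6-dien-2-ol
Conditions: HF·pyridine, THF, 0 °C → rt
Reagents that add atoms: none
Why: Fluoride-mediated desilylation under mildly acidic conditions that leave the alkenyl iodide and the skipped diene untouched.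

Step 16
Reactants: 26 (3Z,6E)-7-iodo-3-methylocta-3,6-dien-2-ol
Product: 27 (3Z,6E)-7-iodo-3-methylocta-3,6-dien-2-one
Conditions: Dess–Martin periodinane, pyridine, CH2Cl2, 0 °C
Reagents that add atoms: none
Why: Dess–Martin oxidation under buffered, non-basic conditions gives the Z enone without isomerising it or moving the skipped diene into conjugation.

**Union and ring closure**

Step 17
Reactants: 27 (3Z,6E)-7-iodo-3-methylocta-3,6-dien-2-one; 16 (2S,5S)-5-{2-[tert-butyl(diphenyl)silyl]oxyethyl}-2-methyl-6-methylidene-7-oxooxepane-2-carbaldehyde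
Product: 30 (4S,7S)-4-{2-[tert-butyl(diphenyl)silyl]oxyethyl}-7-[(1R,4Z,7E)-1-hydroxy-8-iodo-4-methyl-3-oxonona-4,7-dien-1-yl]-7-methyl-3-methylideneoxepan-2-one, via boron enolate 28 (not isolated), via boron aldolate 29 (not isolated)
Conditions: 27, (−)-B-chlorodiisopinocampheylborane [(−)-Ipc2BCl, 1.3 equiv], Et3N, Et2O, −78 → 0 °C; then 16, −78 → −20 °C; MeOH, pH 7 buffer, 30% H2O2, 0 °C
Reagents that add atoms: none
Why: Paterson boron aldol reaction with kinetic enolisation at the methyl group, in which the isopinocampheyl ligands direct attack to the re face of the aldehyde, the same face favoured by the Cornforth model of the α-acyloxy aldehyde, giving 5R.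

Step 18
Reactants: 30 (4S,7S)-4-{2-[tert-butyl(diphenyl)silyl]oxyethyl}-7-[(1R,4Z,7E)-1-hydroxy-8-iodo-4-methyl-3-oxonona-4,7-dien-1-yl]-7-methyl-3-methylideneoxepan-2-one; 31 acetaldehyde
Product: 32 (1R,3R,4Z,7E)-1-[(2S,5S)-5-{2-[tert-butyl(diphenyl)silyl]oxyethyl}-2-methyl-6-methylidene-7-oxooxepan-2-yl]-3-hydroxy-8-iodo-4-methylnona-4,7-dien-1-yl acetate
Conditions: SmI2 (0.3 equiv), MeCHO (6 equiv), THF, −10 °C
Reagents that add atoms: none
Why: Evans–Tishchenko reduction, in which hydride passes intramolecularly from the acetaldehyde hemiacetal of the C5 hydroxyl to the C7 ketone through a samarium-bound chair, giving the 1,3-anti 7R alcohol and leaving the C5 oxygen as its acetate.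

Step 19
Reactants: 32 (1R,3R,4Z,7E)-1-[(2S,5S)-5-{2-[tert-butyl(diphenyl)silyl]oxyethyl}-2-methyl-6-methylidene-7-oxooxepan-2-yl]-3-hydroxy-8-iodo-4-methylnona-4,7-dien-1-yl acetate
Product: 33 (1R,3R,4Z,7E)-3-hydroxy-1-[(2S,5S)-5-(2-hydroxyethyl)-2-methyl-6-methylidene-7-oxooxepan-2-yl]-8-iodo-4-methylnona-4,7-dien-1-yl acetate
Conditions: HF·pyridine, pyridine, THF, 0 °C → rt; used at once
Reagents that add atoms: none
Why: Buffered HF·pyridine desilylation frees the primary alcohol while the acetate, the allylic alcohol and the hindered conjugated lactone (slow to translactonise with the freed δ-hydroxyl) are kept.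

Step 20
Reactants: 33 (1R,3R,4Z,7E)-3-hydroxy-1-[(2S,5S)-5-(2-hydroxyethyl)-2-methyl-6-methylidene-7-oxooxepan-2-yl]-8-iodo-4-methylnona-4,7-dien-1-yl acetate
Product: 34 (1R,3R,4Z,7E)-3-hydroxy-8-iodo-4-methyl-1-[(2S,5S)-2-methyl-6-methylidene-7-oxo-5-(2-oxoethyl)oxepan-2-yl]nona-4,7-dien-1-yl acetate
Conditions: 2,2,6,6-tetramethylpiperidin-1-oxyl (0.2 equiv), PhI(OAc)2 (1.2 equiv), CH2Cl2, rt
Reagents that add atoms: none
Why: Oxoammonium oxidation is selective for the primary alcohol over the hindered secondary allylic alcohol and stops at the aldehyde.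

Step 21
Reactants: 34 (1R,3R,4Z,7E)-3-hydroxy-8-iodo-4-methyl-1-[(2S,5S)-2-methyl-6-methylidene-7-oxo-5-(2-oxoethyl)oxepan-2-yl]nona-4,7-dien-1-yl acetate
Product: 35 (1S,4S,5R,7R,8Z,11E,13R)-5-acetoxy-7,13-dihydroxycembra-8,11,15(17)-trien-16,4-olide
Conditions: CrCl2 (8 equiv), (S)-N-[2-(4-isopropyl-4,5-dihydrooxazol-2-yl)-6-methylphenyl]methanesulfonamide (8.8 equiv), Et3N (8.8 equiv), THF, rt; NiCl2 (0.2 equiv); slow addition of 34 to 2 mM, rt
Reagents that add atoms: none
Why: Intramolecular Nozaki–Hiyama–Kishi reaction, in which NiCl2-catalysed activation of the C–I bond and chromium-mediated addition to the aldehyde under high dilution close the 14-membered ring with retention of the 11E geometry, the chiral sulfonamide ligand on chromium selecting the aldehyde face that gives 13R.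

**Compound list**

1 | cyclohex-2-en-1-one | O=C1C=CCCC1 | starting material
2 | potassium vinyltrifluoroborate | C=C[B-](F)(F)F.[K+] | starting material
3 | (3R)-3-ethenylcyclohexan-1-one | C=C[C@@H]1CCCC(=O)C1 | intermediate
4 | ethyl formate | CCOC=O | starting material
5 | (2Z,5R)-5-ethenyl-2-(hydroxymethylidene)cyclohexan-1-one | C=C[C@@H]1CC/C(=C/O)C(=O)C1 | intermediate
6 | (1S,4R)-4-ethenyl-1-methyl-2-oxocyclohexane-1-carbaldehyde | C=C[C@@H]1CC[C@@](C)(C=O)C(=O)C1 | intermediate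
7 | (2S,5R)-2-(dimethoxymethyl)-5-ethenyl-2-methylcyclohexan-1-one | C=C[C@@H]1CC[C@@](C)(C(OC)OC)C(=O)C1 | intermediate
8 | 9-{2-[(1R,4S)-4-(dimethoxymethyl)-4-methyl-3-oxocyclohexyl]ethyl}-9-borabicyclo[3.3.1]nonane | C(C[C@@H]1CC[C@@](C)(C(OC)OC)C(=O)C1)B1C2CCCC1CCC2 | intermediate (not isolated)
9 | (2S,5S)-2-(dimethoxymethyl)-5-(2-hydroxyethyl)-2-methylcyclohexan-1-one | OCC[C@@H]1CC[C@@](C)(C(OC)OC)C(=O)C1 | intermediate
10 | (2S,5S)-5-{2-[tert-butyl(diphenyl)silyl]oxyethyl}-2-(dimethoxymethyl)-2-methylcyclohexan-1-one | CC(C)(C)[Si](OCC[C@@H]1CC[C@@](C)(C(OC)OC)C(=O)C1)(c1ccccc1)c1ccccc1 | intermediate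
11 | (4S,7S)-4-{2-[tert-butyl(diphenyl)silyl]oxyethyl}-7-(dimethoxymethyl)-7-methyloxepan-2-one | CC(C)(C)[Si](OCC[C@@H]1CC[C@@](C)(C(OC)OC)OC(=O)C1)(c1ccccc1)c1ccccc1 | intermediate
12 | lithium enolate of 11 (C15–C16 enolate) | CC(C)(C)[Si](OCC[C@@H]1CC[C@@](C)(C(OC)OC)OC(O[Li])=C1)(c1ccccc1)c1ccccc1 | intermediate (not isolated)
13 | 3-[(dimethylamino)methyl] derivative of 11 (Mannich base, C15 epimers) | CC(C)(C)[Si](OCC[C@@H]1CC[C@@](C)(C(OC)OC)OC(=O)C1CN(C)C)(c1ccccc1)c1ccccc1 | intermediate (not isolated)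
14 | 3-[(trimethylammonio)methyl] derivative of 11, iodide | CC(C)(C)[Si](OCC[C@@H]1CC[C@@](C)(C(OC)OC)OC(=O)C1C[N+](C)(C)C)(c1ccccc1)c1ccccc1.[I-] | intermediate (not isolated)
15 | (4S,7S)-4-{2-[tert-butyl(diphenyl)silyl]oxyethyl}-7-(dimethoxymethyl)-7-methyl-3-methylideneoxepan-2-one | CC(C)(C)[Si](OCC[C@@H]1CC[C@@](C)(C(OC)OC)OC(=O)C1=C)(c1ccccc1)c1ccccc1 | intermediate
16 | (2S,5S)-5-{2-[tert-butyl(diphenyl)silyl]oxyethyl}-2-methyl-6-methylidene-7-oxooxepane-2-carbaldehyde (fragment A) | CC(C)(C)[Si](OCC[C@@H]1CC[C@@](C)(C=O)OC(=O)C1=C)(c1ccccc1)c1ccccc1 | intermediate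
17 | pent-3-yn-1-ol | CC#CCCO | starting material
18 | zirconocene chloride adduct of 17 (O–Zr and C4–Zr, Zr trans to C2) | C/C(=C\CCO[Zr](Cl)(C1C=CC=C1)C1C=CC=C1)[Zr](Cl)(C1C=CC=C1)C1C=CC=C1 | intermediate (not isolated)
19 | (3E)-4-iodopent-3-en-1-ol | C/C(I)=C\CCO | intermediate
20 | (2E)-2,5-diiodopent-2-ene | C/C(I)=C\CCI | intermediate
21 | [(3E)-4-iodopent-3-en-1-yl](triphenyl)phosphonium iodide | C/C(I)=C\CC[P+](c1ccccc1)(c1ccccc1)c1ccccc1.[I-] | intermediate
22 | 3-hydroxybutan-2-one (acetoin, racemic) | CC(O)C(C)=O | starting material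
23 | 3-[tert-butyl(dimethyl)silyl]oxybutan-2-one (racemic) | CC(O[Si](C)(C)C(C)(C)C)C(C)=O | intermediate
24 | [(3E)-4-iodopent-3-en-1-ylidene](triphenyl)phosphorane | C/C(I)=C\CC=P(c1ccccc1)(c1ccccc1)c1ccccc1 | intermediate (not isolated)
25 | tert-butyl{[(3Z,6E)-7-iodo-3-methylocta-3,6-dien-2-yl]oxy}dimethylsilane (racemic at C2) | CC(O[Si](C)(C)C(C)(C)C)/C(C)=C\C/C=C(\C)I | intermediate
26 | (3Z,6E)-7-iodo-3-methylocta-3,6-dien-2-ol (racemic) | CC(O)/C(C)=C\C/C=C(\C)I | intermediate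
27 | (3Z,6E)-7-iodo-3-methylocta-3,6-dien-2-one (fragment B) | CC(=O)/C(C)=C\C/C=C(\C)I | intermediate
28 | diisopinocampheylboron enolate of 27 (2-boryloxy-1,3,6-triene) | C=C(OB([C@H]1[C@H](C)[C@H]2C[C@@H](C1)C2(C)C)[C@H]1[C@H](C)[C@H]2C[C@@H](C1)C2(C)C)/C(C)=C\C/C=C(\C)I | intermediate (not isolated)
29 | O5-diisopinocampheylboryl aldolate of 30 | CC(C)(C)[Si](OCC[C@@H]1CC[C@@](C)([C@H](OB([C@H]2[C@H](C)[C@H]3C[C@@H](C2)C3(C)C)[C@H]2[C@H](C)[C@H]3C[C@@H](C2)C3(C)C)CC(=O)/C(C)=C\C/C=C(\C)I)OC(=O)C1=C)(c1ccccc1)c1ccccc1 | intermediate (not isolated)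
30 | (4S,7S)-4-{2-[tert-butyl(diphenyl)silyl]oxyethyl}-7-[(1R,4Z,7E)-1-hydroxy-8-iodo-4-methyl-3-oxonona-4,7-dien-1-yl]-7-methyl-3-methylideneoxepan-2-one | CC(C)(C)[Si](OCC[C@@H]1CC[C@@](C)([C@H](O)CC(=O)/C(C)=C\C/C=C(\C)I)OC(=O)C1=C)(c1ccccc1)c1ccccc1 | intermediate
31 | acetaldehyde | CC=O | starting material
32 | (1R,3R,4Z,7E)-1-[(2S,5S)-5-{2-[tert-butyl(diphenyl)silyl]oxyethyl}-2-methyl-6-methylidene-7-oxooxepan-2-yl]-3-hydroxy-8-iodo-4-methylnona-4,7-dien-1-yl acetate | CC(C)(C)[Si](OCC[C@@H]1CC[C@@](C)([C@H](OC(C)=O)C[C@@H](O)/C(C)=C\C/C=C(\C)I)OC(=O)C1=C)(c1ccccc1)c1ccccc1 | intermediate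
33 | (1R,3R,4Z,7E)-3-hydroxy-1-[(2S,5S)-5-(2-hydroxyethyl)-2-methyl-6-methylidene-7-oxooxepan-2-yl]-8-iodo-4-methylnona-4,7-dien-1-yl acetate | OCC[C@@H]1CC[C@@](C)([C@H](OC(C)=O)C[C@@H](O)/C(C)=C\C/C=C(\C)I)OC(=O)C1=C | intermediate
34 | (1R,3R,4Z,7E)-3-hydroxy-8-iodo-4-methyl-1-[(2S,5S)-2-methyl-6-methylidene-7-oxo-5-(2-oxoethyl)oxepan-2-yl]nona-4,7-dien-1-yl acetate | O=CC[C@@H]1CC[C@@](C)([C@H](OC(C)=O)C[C@@H](O)/C(C)=C\C/C=C(\C)I)OC(=O)C1=C | intermediate
35 | (1S,4S,5R,7R,8Z,11E,13R)-5-acetoxy-7,13-dihydroxycembra-8,11,15(17)-trien-16,4-olide (CNP0183491.2) | C=C1C(=O)O[C@@]2(C)CC[C@H]1C[C@@H](O)/C(C)=C/C/C=C(/C)[C@H](O)C[C@H]2OC(C)=O | target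

**Step count**

Total: 21 steps. Longest linear sequence: 14 steps (steps 1–9, then 17–21). The fragment B branch is steps 10–16 (six in line plus step 13).

**Steps most likely to fail**

Step 3 (facial selectivity of the methylation that creates C4; O-methylation and deformylation are side reactions). The fallback sets out from 3 and returns at 6, and replaces substrate control by catalyst control on a β-keto ester. Compound 3 is carboxylated at the less hindered α-carbon (NaH, dimethyl carbonate, THF, reflux) to methyl (4R)-4-ethenyl-2-oxocyclohexane-1-carboxylate F1. This is C-methylated under phase-transfer catalysis (MeI, solid K2CO3, toluene, −20 °C, 2 mol % of 4,4-dibutyl-2,6-bis(3,4,5-trifluorophenyl)-4,5-dihydro-3H-dinaphtho[2,1-c:1',2'-e]azepinium bromide, using the catalyst enantiomer, 11bS or 11bR, that reinforces axial attack) to methyl (1R,4R)-4-ethenyl-1-methyl-2-oxocyclohexane-1-carboxylate F2. LiAlH4 (THF, 0 °C) reduces ester and ketone to (2S,5R)-5-ethenyl-2-(hydroxymethyl)-2-methylcyclohexan-1-ol F3 (mixture at C1), and Swern oxidation of both hydroxyls ((COCl)2, DMSO, Et3N, −78 °C) gives keto aldehyde 6.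

Step 17 (a bulky boron enolate has to add to a neopentyl aldehyde; C5 selectivity and the Z enone are at stake). The fallback sets out from 27 (with 16) and returns at 30, and replaces the closed boron transition state by a Lewis-acid-mediated open one through an isolated enol silane. Ketone 27 is converted with Me3SiOTf and Et3N (CH2Cl2, −78 → 0 °C) into trimethyl{[(3Z,6E)-7-iodo-3-methylocta-1,3,6-trien-2-yl]oxy}silane F4. F4 is added to 16 in a Mukaiyama aldol reaction (BF3·OEt2, CH2Cl2, −78 °C; aqueous NaHCO3 work-up), where only Cornforth control by the α-acyloxy quaternary centre sets C5. The 5R adduct 30 is separated from its epimer and the route continues at step 18.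

Step 21 (ring-closure yield and the C13 configuration, which cannot be corrected afterwards because C7–OH is also free). The fallback sets out from 32 and returns at 35, and sets C13 by oxidation and reagent-controlled reduction instead of in the ring closure.
- The C7 hydroxyl of 32 is protected with 4-methoxybenzyl 2,2,2-trichloroacetimidate and La(OTf)3 (cat.) to give (1R,3R,4Z,7E)-1-[(2S,5S)-5-{2-[tert-butyl(diphenyl)silyl]oxyethyl}-2-methyl-6-methylidene-7-oxooxepan-2-yl]-8-iodo-3-[(4-methoxyphenyl)methoxy]-4-methylnona-4,7-dien-1-yl acetate F5.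
- HF·pyridine gives the primary alcohol (1R,3R,4Z,7E)-1-[(2S,5S)-5-(2-hydroxyethyl)-2-methyl-6-methylidene-7-oxooxepan-2-yl]-8-iodo-3-[(4-methoxyphenyl)methoxy]-4-methylnona-4,7-dien-1-yl acetate F6.
- Dess–Martin oxidation gives the aldehyde (1R,3R,4Z,7E)-8-iodo-3-[(4-methoxyphenyl)methoxy]-4-methyl-1-[(2S,5S)-2-methyl-6-methylidene-7-oxo-5-(2-oxoethyl)oxepan-2-yl]nona-4,7-dien-1-yl acetate F7.
- Ligand-free ring closure (CrCl2, NiCl2 cat., DMSO/THF, 2 mM) gives the 7-O-(4-methoxybenzyl) ether of 35 as a mixture of C13 epimers F8.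
- Dess–Martin oxidation converges both epimers on the 7-O-(4-methoxybenzyl)-13-oxo macrocycle (C13 enone) F9.
- Corey–Bakshi–Shibata reduction with (S)-1-methyl-3,3-diphenyltetrahydro-1H,3H-pyrrolo[1,2-c][1,3,2]oxazaborole and catecholborane (toluene, −78 °C; the alkenyl group acts as the large substituent) gives the (13R)-7-O-(4-methoxybenzyl) ether of 35 F10.
- DDQ (CH2Cl2/pH 7 buffer, 0 °C) removes the ether and gives 35.

**Further compounds**

F1 | step 3 | methyl (4R)-4-ethenyl-2-oxocyclohexane-1-carboxylate | C=C[C@@H]1CCC(C(=O)OC)C(=O)C1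
F2 | step 3 | methyl (1R,4R)-4-ethenyl-1-methyl-2-oxocyclohexane-1-carboxylate | C=C[C@@H]1CC[C@@](C)(C(=O)OC)C(=O)C1
F3 | step 3 | (2S,5R)-5-ethenyl-2-(hydroxymethyl)-2-methylcyclohexan-1-ol (C1 epimers) | C=C[C@@H]1CC[C@@](C)(CO)C(O)C1
F4 | step 17 | trimethyl{[(3Z,6E)-7-iodo-3-methylocta-1,3,6-trien-2-yl]oxy}silane | C=C(O[Si](C)(C)C)/C(C)=C\C/C=C(\C)I
F5 | step 21 | (1R,3R,4Z,7E)-1-[(2S,5S)-5-{2-[tert-butyl(diphenyl)silyl]oxyethyl}-2-methyl-6-methylidene-7-oxooxepan-2-yl]-8-iodo-3-[(4-methoxyphenyl)methoxy]-4-methylnona-4,7-dien-1-yl acetate | CC(C)(C)[Si](OCC[C@@H]1CC[C@@](C)([C@H](OC(C)=O)C[C@@H](OCc2ccc(OC)cc2)/C(C)=C\C/C=C(\C)I)OC(=O)C1=C)(c1ccccc1)c1ccccc1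
F6 | step 21 | (1R,3R,4Z,7E)-1-[(2S,5S)-5-(2-hydroxyethyl)-2-methyl-6-methylidene-7-oxooxepan-2-yl]-8-iodo-3-[(4-methoxyphenyl)methoxy]-4-methylnona-4,7-dien-1-yl acetate | OCC[C@@H]1CC[C@@](C)([C@H](OC(C)=O)C[C@@H](OCc2ccc(OC)cc2)/C(C)=C\C/C=C(\C)I)OC(=O)C1=C
F7 | step 21 | (1R,3R,4Z,7E)-8-iodo-3-[(4-methoxyphenyl)methoxy]-4-methyl-1-[(2S,5S)-2-methyl-6-methylidene-7-oxo-5-(2-oxoethyl)oxepan-2-yl]nona-4,7-dien-1-yl acetate | O=CC[C@@H]1CC[C@@](C)([C@H](OC(C)=O)C[C@@H](OCc2ccc(OC)cc2)/C(C)=C\C/C=C(\C)I)OC(=O)C1=C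
F8 | step 21 | 7-O-(4-methoxybenzyl) ether of 35 as a mixture of C13 epimers | C=C1C(=O)O[C@@]2(C)CC[C@H]1CC(O)/C(C)=C/C/C=C(/C)[C@H](OCc3ccc(OC)cc3)C[C@H]2OC(C)=O
F9 | step 21 | 7-O-(4-methoxybenzyl)-13-oxo analogue of 35 (C13 enone) | C=C1C(=O)O[C@@]2(C)CC[C@H]1CC(=O)/C(C)=C/C/C=C(/C)[C@H](OCc3ccc(OC)cc3)C[C@H]2OC(C)=O
F10 | step 21 | (13R)-7-O-(4-methoxybenzyl) ether of 35 | C=C1C(=O)O[C@@]2(C)CC[C@H]1C[C@@H](O)/C(C)=C/C/C=C(/C)[C@H](OCc3ccc(OC)cc3)C[C@H]2OC(C)=O
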